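**Enzyme clock.** Winter runs 0.120 M·s of enzyme-time, the product of c enzyme and time, while dawn runs 0.0300 M·s, a quarter of that. Watch this number, not the wall clock.

| flask | substrate | enzyme | remark | time |
|---|---|---|---|---|
| north-east | 0.10 M | 0.062 mol% | run made earlier |  |
| south-west | 0.10 M | 0.31 mol% | run made earlier |  |
| north-west | 0.066 M | 0.05 mol% | run made earlier |  |
| summer | 0.025 M | 0.15 mol% |  | 20 min |
| dawn | 0.050 M | 0.05 mol% |  | 20 min |
| winter | 0.050 M | 0.2 mol% |  | 20 min |
| autumn | 0.10 M | 0.05 mol% |  | 20 min |

| run | time / min | target / % | substrate / % |
|---|---|---|---|
| north-east | 2.50 | 78.6 | 17.3 |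
| north-east | 5.00 | 87.5 | 0.1 |
| north-east | 8.00 | 80.9 | 0.2 |
| north-east | 10.0 | 77.2 | 0.1 |
| north-east | 12.0 | 73.4 | 0 |
| north-east | 15.0 | 69.8 | 0.1 |
| south-west | 1.00 | 88.3 | 0.2 |
| south-west | 2.50 | 73.6 | 0.4 |
| south-west | 5.00 | 64.8 | 0 |
| south-west | 8.00 | 61.5 | 0 |
| south-west | 10.0 | 61.6 | 0.5 |
| south-west | 15.0 | 61.7 | 0.3 |
| north-west | 1.00 | 26.9 | 72.8 |
| north-west | 2.00 | 51.8 | 47.2 |
| north-west | 4.00 | 89.7 | 6.6 |
| north-west | 8.00 | 88.5 | 0 |
| north-west | 15.0 | 79.7 | 0 |

(standard deviation of a reading: 0.3 percentage points)

- on the list of suspects stand: target + enzyme <-> isomer of the product + enzyme; substrate + enzyme -> target + enzyme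

1. the flasks put in order of amount of target, in percent of the substrate charged, best first, at 20 min (summer / dawn / winter / autumn)
2. the same order at 1.0 min (summer / dawn / winter / autumn)
3. the amount of target, in percent of the substrate charged of the flask you put first, at 20 min
4. the amount of target, in percent of the substrate charged of the flask you put last, at 20 min

**First instants.** In the north-west run, substrate falls 26 percentage points between 1.00 min and 2.00 min. Divided by the loading, that is 512 min⁻¹. On this straight line, the share converted is this figure times loading times time, and c substrate cancels. At 1.0 min I reckon 76.8% for summer and 25.6% for dawn and autumn, while for winter the line gives 102%, more than the charge holds, so winter's line must bend before then. So I expect winter first and summer second, with autumn just ahead of dawn because its c substrate is higher and should keep the line straight longer.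

**The middle.** At 4.00 min the north-west readings show 89.7% target and 6.6% substrate, so about 3.70% has become isomer of the product. In the north-west readings target is near its top here, and isomerisation is about to matter.

**The end.** Without substrate, target sinks towards the south-west plateau of 61.7%. If both steps scale with c enzyme, dividing one rate by the other removes time, and at fixed c substrate the flask moves on enzyme-time. I call the enzyme-time that halves target's excess over the plateau the half-clock, a pseudo-first-order decay at constant enzyme. The south-west run gives 0.0240 M·s. The north-west run, with the south-west run holding ten times its c enzyme, gives 0.0241 M·s, nearly the same.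

**My reckoning.** Dawn's clock is the shortest, and it lies close to the north-west clock of 0.0297 M·s at 15.0 min, so for dawn I expect about 79.7%. Winter's is the longest. Carrying the south-west reading at 5.00 min forward to winter's clock gives 63.1%. So at 20 min I expect the order of the clocks, shortest first.

**Forecast, result.** The forecast, holding that “The relaxation rate scales with molar enzyme”, gives dawn > summer > autumn > winter at 20 min and winter > summer > autumn > dawn at 1.0 min, with 78.8% and 62.8%. The flasks give dawn > summer > autumn > winter and winter > summer > autumn > dawn, with 79.0% and 62.6%.

    target + enzyme ⇌ isomer of the product + enzyme, rate k1*[enzyme]*[target] forward; the back reaction follows from the equilibrium constant (K = 0.630, k = 677 M⁻¹ min⁻¹)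
    substrate + enzyme → target + enzyme, rate k2*[substrate]*[enzyme]/(1 + ([substrate]/Km2)) (6.85 mM, k = 89100 M⁻¹ min⁻¹)

**What happened.** In dawn, the substrate step carried target to 26.1% at 1.00 min, and by 10.0 min substrate stood at 0% and target at 88.7%. With substrate at that level, the turning of target into isomer of the product took target to 79.0% at 20.0 min, on a half-clock worth 16.0 min in dawn. A longer run would undo the order: at 200 min, about 12.5 half-clocks for dawn, dawn stands at 61.4% and winter at 61.3%.

**Second flask.** The neighbour is dawn at 0.020 M substrate, with clock 0.0120 M·s, half a half-clock. Running dawn's excess back by the difference gives about 90.8%, and the flask gives 89.9%.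

All runs are simulated from invented constants, noise included.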